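**Plan**

1. Retrosynthetic cuts: the O3 and O9 allyl ethers last; then C6a–C11a and O11–C11a together (rings B and C); then C11a–S, C6–C6a (aryloxymethyl anion plus ring-D aldehyde) and the aryl–prenyl and chromene bonds of the two aldehydes (prenyl = 3-methylbut-2-en-1-yl).
2. Enabling feature (pterocarpan numbering): C11a is bonded to both C6a and O11, the two termini of an o-quinone methide of ring D (C10a=O, C6b=C6a; the C10a oxygen is ortho to the C6b–C6a bond). C11a can therefore enter as a sulfonium-ylide carbon carried on ring A and tethered through O5–C6.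
3. Forward: the ring-A aldehyde (Stille prenylation, O-allylation, stannylmethyl ether, acetal) and the ring-D aldehyde (chromene by propargyl ether rearrangement, C10 prenyl by allyl Claisen and cross-metathesis) are joined at C6–C6a. The ring-A CHO is reduced and converted to the thiolanium salt, rings B then C close in one operation, and deallylation ends the route.
4. Stereochemistry: C11a comes from the C2-symmetric (2R,5R)-2,5-dimethylthiolane (double inversion of (2S,5S)-hexane-2,5-diol). C6a follows from the trans betaine, the only one that can close by SN2, which enforces the cis B/C fusion. The acetate carbon is racemic and is erased.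

Key step: step 16

Assumption: the benzylide of the (2R,5R)-thiolanium is taken to bond through the face remote from the ring methyl cis to the ylide carbon (aryl anti to the ring), the sense in which this sulfide is known to give (S,S)-stilbene oxides; by the CIP rules this gives the (11aS) betaine and 11aR after inversion.

**Route**

Step 1
Reactants: 1 5-bromo-2,4-dihydroxybenzaldehyde; 2 tributyl(3-methylbut-2-en-1-yl)stannane
Product: 3 2,4-dihydroxy-5-prenylbenzaldehyde
Conditions: Pd(PPh3)4 (5 mol%), DMF, 95 °C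
Reagents that add atoms: tributyl(3-methylbut-2-en-1-yl)stannane, CCCC[Sn](CCCC)(CCCC)CC=C(C)C
Why: Stille cross-coupling needs no base, so the free phenols and the aldehyde are tolerated, and the allyl unit should be delivered at its unsubstituted terminus to give the linear prenyl arene.

Step 2
Reactants: 3 2,4-dihydroxy-5-prenylbenzaldehyde; 4 allyl bromide
Product: 5 4-(allyloxy)-2-hydroxy-5-prenylbenzaldehyde
Conditions: allyl bromide (1.1 equiv), KHCO3, DMF, 40 °C
Reagents that add atoms: allyl bromide, C=CCBr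
Why: Williamson etherification with a weak base alkylates only the more acidic 4-OH (para to the formyl group), while the 2-OH stays hydrogen-bonded to the aldehyde.

Step 3
Reactants: 5 4-(allyloxy)-2-hydroxy-5-prenylbenzaldehyde; 6 tributyl(iodomethyl)stannane
Product: 7 4-(allyloxy)-5-prenyl-2-[(tributylstannyl)methoxy]benzaldehyde
Conditions: K2CO3, DMF, 55 °C
Reagents that add atoms: tributyl(iodomethyl)stannane, CCCC[Sn](CI)(CCCC)CCCC
Why: Williamson etherification (SN2) of the remaining phenol with the primary iodide installs the future C6 as a stannylmethyl ether.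

Step 4
Reactants: 7 4-(allyloxy)-5-prenyl-2-[(tributylstannyl)methoxy]benzaldehyde; 8 trimethyl orthoformate
Product: 9 {[5-(allyloxy)-2-(dimethoxymethyl)-4-prenylphenoxy]methyl}tributylstannane
Conditions: HC(OMe)3, PPTS (cat.), MeOH, rt; Et3N quench
Reagents that add atoms: trimethyl orthoformate, COC(OC)OC
Why: Acid-catalysed acetalisation masks the aldehyde against butyllithium, and PPTS is too weak an acid to protodestannylate the α-alkoxystannane.

Step 5
Reactants: 10 2,4,5-trihydroxybenzaldehyde; 4 allyl bromide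
Product: 11 4-(allyloxy)-2,5-dihydroxybenzaldehyde
Conditions: allyl bromide (1.05 equiv), KHCO3, DMF, 40 °C, argon
Reagents that add atoms: allyl bromide, C=CCBr
Why: Williamson etherification under weak base selects the 4-OH, the most acidic of the three (para to the formyl group), as in 3,4- and 2,4-dihydroxybenzaldehydes.

Step 6
Reactants: 11 4-(allyloxy)-2,5-dihydroxybenzaldehyde; 12 3-chloro-3-methylbut-1-yne
Product: 13 4-(allyloxy)-2-hydroxy-5-[(2-methylbut-3-yn-2-yl)oxy]benzaldehyde
Conditions: DBU, CuCl2 (cat.), MeCN, 0 °C, argon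
Reagents that add atoms: 3-chloro-3-methylbut-1-yne, C#CC(C)(C)Cl
Why: Copper-catalysed O-alkylation with the tertiary propargylic chloride goes to the free 5-OH because the 2-OH is locked in the hydrogen bond to the aldehyde.

Step 7
Reactants: 13 4-(allyloxy)-2-hydroxy-5-[(2-methylbut-3-yn-2-yl)oxy]benzaldehyde
Product: 15 7-allyl-6,8-dihydroxy-2,2-dimethyl-2H-chromene-5-carbaldehyde, via 8-(allyloxy)-6-hydroxy-2,2-dimethyl-2H-chromene-5-carbaldehyde 14 (not isolated)
Conditions: PhNEt2, 150 °C then 195 °C, argon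
Reagents that add atoms: none
Why: Propargyl ether Claisen rearrangement to C6 of 13 (the only free position ortho to O5), 1,5-H shift and oxa-6π electrocyclisation give the 2,2-dimethylchromene, and at the higher temperature the aromatic Claisen rearrangement moves the allyl group from O4 to C3, its only free ortho carbon.

Step 8
Reactants: 15 7-allyl-6,8-dihydroxy-2,2-dimethyl-2H-chromene-5-carbaldehyde; 16 2-methylbut-2-ene
Product: 17 6,8-dihydroxy-2,2-dimethyl-7-prenyl-2H-chromene-5-carbaldehyde
Conditions: second-generation Grubbs catalyst (5 mol%), 2-methylbut-2-ene/CH2Cl2, 40 °C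
Reagents that add atoms: 2-methylbut-2-ene, CC=C(C)C
Why: Olefin cross-metathesis exchanges the terminal allyl group for prenyl, and the trisubstituted product and the hindered chromene double bond should not react further.

Step 9
Reactants: 17 6,8-dihydroxy-2,2-dimethyl-7-prenyl-2H-chromene-5-carbaldehyde; 4 allyl bromide
Product: 18 8-(allyloxy)-6-hydroxy-2,2-dimethyl-7-prenyl-2H-chromene-5-carbaldehyde
Conditions: allyl bromide, K2CO3 (1.2 equiv), acetone, 50 °C
Reagents that add atoms: allyl bromide, C=CCBr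
Why: Williamson etherification of the non-chelated 8-OH (para to the formyl group, the future O9), while the 6-OH remains hydrogen-bonded to the aldehyde.

Step 10
Reactants: 18 8-(allyloxy)-6-hydroxy-2,2-dimethyl-7-prenyl-2H-chromene-5-carbaldehyde; 19 tert-butyldimethylsilyl chloride
Product: 20 8-(allyloxy)-6-[(tert-butyldimethylsilyl)oxy]-2,2-dimethyl-7-prenyl-2H-chromene-5-carbaldehyde
Conditions: TBSCl, imidazole, DMAP (cat.), DMF, 40 °C
Reagents that add atoms: tert-butyldimethylsilyl chloride, CC(C)(C)[Si](C)(C)Cl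
Why: Silylation of the chelated phenol (future O11) installs the fluoride-labile trigger for the quinone methide.

Step 11
Reactants: 21 (2S,5S)-hexane-2,5-diol; 22 methanesulfonyl chloride
Product: 23 (2S,5S)-hexane-2,5-diyl dimethanesulfonate
Conditions: MsCl, Et3N, CH2Cl2, 0 °C
Reagents that add atoms: methanesulfonyl chloride, CS(=O)(=O)Cl
Why: Mesylation of both secondary alcohols takes place at oxygen and leaves the two stereocentres untouched.

Step 12
Reactants: 23 (2S,5S)-hexane-2,5-diyl dimethanesulfonate; 24 sodium sulfide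
Product: 25 (2R,5R)-2,5-dimethylthiolane
Conditions: Na2S·9H2O, DMSO, rt to 40 °C
Reagents that add atoms: sodium sulfide, [Na+].[Na+].[S-2]
Why: Double SN2 displacement by sulfide (intermolecular, then 5-exo-tet) inverts both centres, so the (2S,5S)-diol gives the (2R,5R)-thiolane.

Step 13
Reactants: 9 {[5-(allyloxy)-2-(dimethoxymethyl)-4-prenylphenoxy]methyl}tributylstannane; 20 8-(allyloxy)-6-[(tert-butyldimethylsilyl)oxy]-2,2-dimethyl-7-prenyl-2H-chromene-5-carbaldehyde; 26 acetic anhydride
Product: 30 2-[5-(allyloxy)-2-formyl-4-prenylphenoxy]-1-[8-(allyloxy)-6-(tert-butyldimethylsilyloxy)-2,2-dimethyl-7-prenyl-2H-chromen-5-yl]ethyl acetate (racemic), via {[5-(allyloxy)-2-(dimethoxymethyl)-4-prenylphenoxy]methyl}lithium 27 (not isolated), via the lithium alkoxide adduct 28 (not isolated), via the acetate dimethyl acetal 29 (not isolated)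
Conditions: n-BuLi, THF, −78 °C, 10 min; add 20, −78 °C; Ac2O, −78 to −30 °C; aq NH4Cl; then PPTS (cat.), acetone/H2O, rt
Reagents that add atoms: acetic anhydride, CC(=O)OC(C)=O; water, O
Why: Tin–lithium exchange of the α-alkoxystannane gives an aryloxymethyllithium that adds to the aldehyde (C6–C6a); acetylating the lithium alkoxide cold pre-empts O-to-O silyl migration from the ortho silyl ether, the electron-rich aryl acetal hydrolyses under PPTS without loss of the silyl ether or acetate, and the new carbinol centre is racemic but becomes sp2 in step 16.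

Step 14
Reactants: 30 2-[5-(allyloxy)-2-formyl-4-prenylphenoxy]-1-[8-(allyloxy)-6-(tert-butyldimethylsilyloxy)-2,2-dimethyl-7-prenyl-2H-chromen-5-yl]ethyl acetate
Product: 31 2-[5-(allyloxy)-2-(hydroxymethyl)-4-prenylphenoxy]-1-[8-(allyloxy)-6-(tert-butyldimethylsilyloxy)-2,2-dimethyl-7-prenyl-2H-chromen-5-yl]ethyl acetate (racemic)
Conditions: NaBH4, THF/EtOH, −20 °C; aq NH4Cl
Reagents that add atoms: none
Why: Borohydride reduction of the aryl aldehyde should be faster than any attack on the hindered secondary acetate or the aryl silyl ether under brief, cold conditions.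

Step 15
Reactants: 31 2-[5-(allyloxy)-2-(hydroxymethyl)-4-prenylphenoxy]-1-[8-(allyloxy)-6-(tert-butyldimethylsilyloxy)-2,2-dimethyl-7-prenyl-2H-chromen-5-yl]ethyl acetate; 25 (2R,5R)-2,5-dimethylthiolane; 32 sodium tetrafluoroborate
Product: 35 (2R,5R)-1-{4-(allyloxy)-2-[2-acetoxy-2-(8-(allyloxy)-6-(tert-butyldimethylsilyloxy)-2,2-dimethyl-7-prenyl-2H-chromen-5-yl)ethoxy]-5-prenylbenzyl}-2,5-dimethylthiolan-1-ium tetrafluoroborate (both epimers at the acetate carbon), via the benzylic methanesulfonate 33 (not isolated), via the thiolanium methanesulfonate 34 (not isolated)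
Conditions: Ms2O, 2,6-di-tert-butyl-4-methylpyridine, 25 (3 equiv), CH2Cl2, −40 to 0 °C; then sat. aq NaBF4 (anion exchange), 0 °C; precipitated and used crude
Reagents that add atoms: sodium tetrafluoroborate, [Na+].F[B-](F)(F)F
Why: The 2,4-dialkoxybenzyl mesylate formed in situ is reactive enough to S-alkylate the hindered sulfide without acid, exchange to tetrafluoroborate removes any nucleophilic counter-ion, and the C2-symmetric sulfide gives a single sulfonium configuration.

Step 16
Reactants: 35 (2R,5R)-1-{4-(allyloxy)-2-[2-acetoxy-2-(8-(allyloxy)-6-(tert-butyldimethylsilyloxy)-2,2-dimethyl-7-prenyl-2H-chromen-5-yl)ethoxy]-5-prenylbenzyl}-2,5-dimethylthiolan-1-ium tetrafluoroborate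
Product: 38 (6aR,11aR)-3,9-di-O-allyl-lespecyrtin E3, via the ring-D o-quinone methide carrying the ring-A thiolanium benzylide 36 (not isolated), via the trans phenoxide–sulfonium betaine (6aR,11aS) 37 (not isolated)
Conditions: CsF (3 equiv), 18-crown-6 (cat.), Cs2CO3 (3 equiv), MeCN (0.002 M), −20 °C to rt
Reagents that add atoms: none
Why: Proposed new method: fluoride cleaves the aryl silyl ether and the C10a phenoxide expels the C6a acetate (1,4-elimination) to give the ring-D o-quinone methide, while carbonate turns the thiolanium into its benzylide, whose carbon (C11a) adds to the methide carbon C6a to give betaine 37, which closes when O11 displaces the sulfide with inversion at C11a. The closest known reaction is the intermolecular [4+1] annulation of sulfonium ylides with o-quinone methides generated in situ from o-silyloxybenzyl or 2-(1-tosylalkyl)phenol precursors to give 2,3-dihydrobenzofurans, including chiral-sulfide variants; tethering the partners through O5–C6 so that a chroman forms as well is new. Ring B closes by 6-exo-trig conjugate addition (ring D rearomatises to the phenoxide) and ring C by 5-exo-tet SN2. C11a is controlled by the C2-symmetric sulfide, whose methyl group cis to the ylide carbon shields one face so that C6a bonds on the other and the (11aS) betaine inverts to 11aR; C6a follows because only the betaine with sulfonium trans to the ring-D aryl on the new chroman can place O11 anti to the C–S bond, which gives the cis fusion and 6aR. The step needs intramolecular capture to outrun tautomerisation of the methide to the vinyl phenol, its dimerisation and intermolecular ylide–methide coupling; high dilution, the six-membered transition state and release of the methide in the presence of the ylide should secure this, and both epimers of 35 converge because the acetate carbon becomes sp2.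

Step 17
Reactants: 38 (6aR,11aR)-3,9-di-O-allyl-lespecyrtin E3
Product: 39 lespecyrtin E3
Conditions: Pd(PPh3)4 (5 mol%), morpholine, THF, rt
Reagents that add atoms: none
Why: Tsuji–Trost deallylation transfers both O-allyl groups to morpholine under neutral conditions, which should leave the prenyl groups, the chromene, the benzylic C11a–O11 bond and both stereocentres untouched.

**Compound list**

1 | 5-bromo-2,4-dihydroxybenzaldehyde | O=Cc1cc(Br)c(O)cc1O | starting material
2 | tributyl(3-methylbut-2-en-1-yl)stannane | CCCC[Sn](CCCC)(CCCC)CC=C(C)C | starting material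
3 | 2,4-dihydroxy-5-prenylbenzaldehyde | O=Cc1cc(CC=C(C)C)c(O)cc1O | intermediate
4 | allyl bromide | C=CCBr | starting material
5 | 4-(allyloxy)-2-hydroxy-5-prenylbenzaldehyde | O=Cc1cc(CC=C(C)C)c(OCC=C)cc1O | intermediate
6 | tributyl(iodomethyl)stannane | CCCC[Sn](CI)(CCCC)CCCC | starting material
7 | 4-(allyloxy)-5-prenyl-2-[(tributylstannyl)methoxy]benzaldehyde | O=Cc1cc(CC=C(C)C)c(OCC=C)cc1OC[Sn](CCCC)(CCCC)CCCC | intermediate
8 | trimethyl orthoformate | COC(OC)OC | starting material
9 | {[5-(allyloxy)-2-(dimethoxymethyl)-4-prenylphenoxy]methyl}tributylstannane | COC(OC)c1cc(CC=C(C)C)c(OCC=C)cc1OC[Sn](CCCC)(CCCC)CCCC | intermediate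
10 | 2,4,5-trihydroxybenzaldehyde | O=Cc1cc(O)c(O)cc1O | starting material
11 | 4-(allyloxy)-2,5-dihydroxybenzaldehyde | O=Cc1cc(O)c(OCC=C)cc1O | intermediate
12 | 3-chloro-3-methylbut-1-yne | C#CC(C)(C)Cl | starting material
13 | 4-(allyloxy)-2-hydroxy-5-[(2-methylbut-3-yn-2-yl)oxy]benzaldehyde | O=Cc1cc(OC(C)(C)C#C)c(OCC=C)cc1O | intermediate
14 | 8-(allyloxy)-6-hydroxy-2,2-dimethyl-2H-chromene-5-carbaldehyde | O=Cc1c2C=CC(C)(C)Oc2c(OCC=C)cc1O | intermediate (not isolated)
15 | 7-allyl-6,8-dihydroxy-2,2-dimethyl-2H-chromene-5-carbaldehyde | O=Cc1c2C=CC(C)(C)Oc2c(O)c(CC=C)c1O | intermediate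
16 | 2-methylbut-2-ene | CC=C(C)C | starting material
17 | 6,8-dihydroxy-2,2-dimethyl-7-prenyl-2H-chromene-5-carbaldehyde | O=Cc1c2C=CC(C)(C)Oc2c(O)c(CC=C(C)C)c1O | intermediate
18 | 8-(allyloxy)-6-hydroxy-2,2-dimethyl-7-prenyl-2H-chromene-5-carbaldehyde | O=Cc1c2C=CC(C)(C)Oc2c(OCC=C)c(CC=C(C)C)c1O | intermediate
19 | tert-butyldimethylsilyl chloride | CC(C)(C)[Si](C)(C)Cl | starting material
20 | 8-(allyloxy)-6-[(tert-butyldimethylsilyl)oxy]-2,2-dimethyl-7-prenyl-2H-chromene-5-carbaldehyde | O=Cc1c2C=CC(C)(C)Oc2c(OCC=C)c(CC=C(C)C)c1O[Si](C)(C)C(C)(C)C | intermediate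
21 | (2S,5S)-hexane-2,5-diol | C[C@H](O)CC[C@H](C)O | starting material
22 | methanesulfonyl chloride | CS(=O)(=O)Cl | starting material
23 | (2S,5S)-hexane-2,5-diyl dimethanesulfonate | C[C@H](OS(C)(=O)=O)CC[C@H](C)OS(C)(=O)=O | intermediate
24 | sodium sulfide (used as the nonahydrate) | [Na+].[Na+].[S-2] | starting material
25 | (2R,5R)-2,5-dimethylthiolane | C[C@@H]1CC[C@@H](C)S1 | intermediate
26 | acetic anhydride | CC(=O)OC(C)=O | starting material
27 | {[5-(allyloxy)-2-(dimethoxymethyl)-4-prenylphenoxy]methyl}lithium | [Li]COc1cc(OCC=C)c(CC=C(C)C)cc1C(OC)OC | intermediate (not isolated)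
28 | lithium 2-[5-(allyloxy)-2-(dimethoxymethyl)-4-prenylphenoxy]-1-[8-(allyloxy)-6-(tert-butyldimethylsilyloxy)-2,2-dimethyl-7-prenyl-2H-chromen-5-yl]ethoxide (racemic) | [Li]OC(COc1cc(OCC=C)c(CC=C(C)C)cc1C(OC)OC)c1c2C=CC(C)(C)Oc2c(OCC=C)c(CC=C(C)C)c1O[Si](C)(C)C(C)(C)C | intermediate (not isolated)
29 | 2-[5-(allyloxy)-2-(dimethoxymethyl)-4-prenylphenoxy]-1-[8-(allyloxy)-6-(tert-butyldimethylsilyloxy)-2,2-dimethyl-7-prenyl-2H-chromen-5-yl]ethyl acetate (racemic) | CC(=O)OC(COc1cc(OCC=C)c(CC=C(C)C)cc1C(OC)OC)c1c2C=CC(C)(C)Oc2c(OCC=C)c(CC=C(C)C)c1O[Si](C)(C)C(C)(C)C | intermediate (not isolated)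
30 | 2-[5-(allyloxy)-2-formyl-4-prenylphenoxy]-1-[8-(allyloxy)-6-(tert-butyldimethylsilyloxy)-2,2-dimethyl-7-prenyl-2H-chromen-5-yl]ethyl acetate (racemic) | CC(=O)OC(COc1cc(OCC=C)c(CC=C(C)C)cc1C=O)c1c2C=CC(C)(C)Oc2c(OCC=C)c(CC=C(C)C)c1O[Si](C)(C)C(C)(C)C | intermediate
31 | 2-[5-(allyloxy)-2-(hydroxymethyl)-4-prenylphenoxy]-1-[8-(allyloxy)-6-(tert-butyldimethylsilyloxy)-2,2-dimethyl-7-prenyl-2H-chromen-5-yl]ethyl acetate (racemic) | CC(=O)OC(COc1cc(OCC=C)c(CC=C(C)C)cc1CO)c1c2C=CC(C)(C)Oc2c(OCC=C)c(CC=C(C)C)c1O[Si](C)(C)C(C)(C)C | intermediate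
32 | sodium tetrafluoroborate | [Na+].F[B-](F)(F)F | starting material
33 | 2-{5-(allyloxy)-2-[(methylsulfonyloxy)methyl]-4-prenylphenoxy}-1-[8-(allyloxy)-6-(tert-butyldimethylsilyloxy)-2,2-dimethyl-7-prenyl-2H-chromen-5-yl]ethyl acetate | CC(=O)OC(COc1cc(OCC=C)c(CC=C(C)C)cc1COS(C)(=O)=O)c1c2C=CC(C)(C)Oc2c(OCC=C)c(CC=C(C)C)c1O[Si](C)(C)C(C)(C)C | intermediate (not isolated)
34 | (2R,5R)-1-{4-(allyloxy)-2-[2-acetoxy-2-(ring-D aryl)ethoxy]-5-prenylbenzyl}-2,5-dimethylthiolan-1-ium methanesulfonate | CC(=O)OC(COc1cc(OCC=C)c(CC=C(C)C)cc1C[S+]1[C@H](C)CC[C@H]1C)c1c2C=CC(C)(C)Oc2c(OCC=C)c(CC=C(C)C)c1O[Si](C)(C)C(C)(C)C.CS(=O)(=O)[O-] | intermediate (not isolated)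
35 | (2R,5R)-1-{4-(allyloxy)-2-[2-acetoxy-2-(8-(allyloxy)-6-(tert-butyldimethylsilyloxy)-2,2-dimethyl-7-prenyl-2H-chromen-5-yl)ethoxy]-5-prenylbenzyl}-2,5-dimethylthiolan-1-ium tetrafluoroborate (epimers at the acetate carbon) | CC(=O)OC(COc1cc(OCC=C)c(CC=C(C)C)cc1C[S+]1[C@H](C)CC[C@H]1C)c1c2C=CC(C)(C)Oc2c(OCC=C)c(CC=C(C)C)c1O[Si](C)(C)C(C)(C)C.F[B-](F)(F)F | intermediate
36 | ring-D o-quinone methide (C10a=O, C6b=C6a) tethered through O5–C6 to the ring-A benzylide of the (2R,5R)-thiolanium | O=C1C(CC=C(C)C)=C(OCC=C)C2=C(C=CC(C)(C)O2)C1=CCOc1cc(OCC=C)c(CC=C(C)C)cc1[CH-][S+]1[C@H](C)CC[C@H]1C | intermediate (not isolated)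
37 | trans betaine: 7-(allyloxy)-6-prenylchroman with the ring-D phenoxide at C3 (C6a, R) and the (2R,5R)-thiolanium at C4 (C11a, S) | CC(C)=CCc1cc2c(cc1OCC=C)OC[C@@H](c1c3C=CC(C)(C)Oc3c(OCC=C)c(CC=C(C)C)c1[O-])[C@@H]2[S+]1[C@H](C)CC[C@H]1C | intermediate (not isolated)
38 | (6aR,11aR)-3,9-di-O-allyl-lespecyrtin E3 | CC(C)=CCc1cc2c(cc1OCC=C)OC[C@H]1c3c4c(c(OCC=C)c(CC=C(C)C)c3O[C@@H]21)OC(C)(C)C=C4 | intermediate
39 | lespecyrtin E3 | CC(C)=CCc1cc2c(cc1O)OC[C@H]1c3c4c(c(O)c(CC=C(C)C)c3O[C@@H]21)OC(C)(C)C=C4 | target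

**Totals**

Total step count: 17. Longest linear sequence: 11 steps (steps 5–10, then 13–17, from 2,4,5-trihydroxybenzaldehyde).

**Steps most likely to fail**

1. Step 16 (proposed new method). The ylide may decompose before it meets the methide (β-elimination within the thiolanium ring, or ionisation of the electron-rich benzyl sulfonium). The methide may tautomerise to the vinyl phenol. The ylide face or the betaine geometry may be poorly controlled. The fallback sets out from aldehyde 30 and returns at 38, using known reaction types. A triazolium-derived carbene with CsF should give the racemic, epimerisable 7-(allyloxy)-3-[8-(allyloxy)-6-hydroxy-2,2-dimethyl-7-prenyl-2H-chromen-5-yl]-6-prenylchroman-4-one F1. This is acyl-anion addition of the ring-A aldehyde to the fluoride-released o-quinone methide, known intermolecularly, combined with the classical intramolecular Stetter closure of chroman-4-ones. Asymmetric transfer hydrogenation with dynamic kinetic resolution (RuCl(p-cymene)[(R,R)-TsDPEN], HCO2H/Et3N) should then give the cis-(3R,4R)-isoflavan-4-ol F2. Mild acid (PPTS, CH2Cl2) closes ring C through the benzylic cation, cis to the C3 aryl group, to give 38.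

2. Step 13. The aryloxymethyllithium may decompose as a carbenoid, or the silyl group may migrate to the new alkoxide before acetylation and release the methide prematurely. The fallback sets out from phenol 18 and salicylaldehyde 5 and returns at 30. Compound 18 is protected (SEMCl, i-Pr2NEt) as 8-(allyloxy)-2,2-dimethyl-7-prenyl-6-{[2-(trimethylsilyl)ethoxy]methoxy}-2H-chromene-5-carbaldehyde F3. Corey–Chaykovsky methylenation (Me3SI, NaH, DMSO/THF) gives the aryl oxirane F4. Opening at the terminal carbon by the phenoxide of 5 (K2CO3, DMF, 70 °C) gives the β-hydroxy ether F5, whose SEM group cannot migrate. Fluoride (TBAF, DMPU, 60 °C) gives the phenol–alcohol diol F6. Phenol-selective silylation (TBSCl, imidazole) gives the aryl silyl ether F7, and acetylation (Ac2O, DMAP) gives 30.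

3. Step 15. The 2,4-dialkoxybenzyl cation may be lost to oligomerisation before the hindered sulfide captures it, or the salt may solvolyse during anion exchange. The fallback sets out from aldehyde 30 and sulfide 25 and returns at 38, forming the ylide by carbene transfer without isolating any sulfonium salt. Compound 30 and TsNHNH2 give the N-tosylhydrazone F8. Its sodium salt (NaH; then BnEt3NCl, MeCN, 40 °C) releases the aryldiazomethane F9. Rh2(OAc)4 transfers the carbene to 25 with CsF in the same flask, so that ylide 36 forms directly and continues to 38 as in step 16.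

**Further compounds**

F1 | step 16 | 7-(allyloxy)-3-[8-(allyloxy)-6-hydroxy-2,2-dimethyl-7-prenyl-2H-chromen-5-yl]-6-prenylchroman-4-one (racemic) | O=C1c2cc(CC=C(C)C)c(OCC=C)cc2OCC1c1c2C=CC(C)(C)Oc2c(OCC=C)c(CC=C(C)C)c1O
F2 | step 16 | (3R,4R)-7-(allyloxy)-3-[8-(allyloxy)-6-hydroxy-2,2-dimethyl-7-prenyl-2H-chromen-5-yl]-6-prenylchroman-4-ol | O[C@H]1c2cc(CC=C(C)C)c(OCC=C)cc2OC[C@H]1c3c4C=CC(C)(C)Oc4c(OCC=C)c(CC=C(C)C)c3O
F3 | step 13 | 8-(allyloxy)-2,2-dimethyl-7-prenyl-6-{[2-(trimethylsilyl)ethoxy]methoxy}-2H-chromene-5-carbaldehyde | O=Cc1c2C=CC(C)(C)Oc2c(OCC=C)c(CC=C(C)C)c1OCOCC[Si](C)(C)C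
F4 | step 13 | 2-[8-(allyloxy)-2,2-dimethyl-7-prenyl-6-{[2-(trimethylsilyl)ethoxy]methoxy}-2H-chromen-5-yl]oxirane (racemic) | C1OC1c1c2C=CC(C)(C)Oc2c(OCC=C)c(CC=C(C)C)c1OCOCC[Si](C)(C)C
F5 | step 13 | 4-(allyloxy)-2-{2-hydroxy-2-[8-(allyloxy)-2,2-dimethyl-7-prenyl-6-{[2-(trimethylsilyl)ethoxy]methoxy}-2H-chromen-5-yl]ethoxy}-5-prenylbenzaldehyde | OC(COc1cc(OCC=C)c(CC=C(C)C)cc1C=O)c1c2C=CC(C)(C)Oc2c(OCC=C)c(CC=C(C)C)c1OCOCC[Si](C)(C)C
F6 | step 13 | 4-(allyloxy)-2-{2-hydroxy-2-[8-(allyloxy)-6-hydroxy-2,2-dimethyl-7-prenyl-2H-chromen-5-yl]ethoxy}-5-prenylbenzaldehyde | OC(COc1cc(OCC=C)c(CC=C(C)C)cc1C=O)c1c2C=CC(C)(C)Oc2c(OCC=C)c(CC=C(C)C)c1O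
F7 | step 13 | 4-(allyloxy)-2-{2-hydroxy-2-[8-(allyloxy)-6-(tert-butyldimethylsilyloxy)-2,2-dimethyl-7-prenyl-2H-chromen-5-yl]ethoxy}-5-prenylbenzaldehyde | OC(COc1cc(OCC=C)c(CC=C(C)C)cc1C=O)c1c2C=CC(C)(C)Oc2c(OCC=C)c(CC=C(C)C)c1O[Si](C)(C)C(C)(C)C
F8 | step 15 | N-tosylhydrazone of aldehyde 30 | CC(=O)OC(COc1cc(OCC=C)c(CC=C(C)C)cc1C=NNS(=O)(=O)c1ccc(C)cc1)c1c2C=CC(C)(C)Oc2c(OCC=C)c(CC=C(C)C)c1O[Si](C)(C)C(C)(C)C
F9 | step 15 | aryldiazomethane derived from 30 | CC(=O)OC(COc1cc(OCC=C)c(CC=C(C)C)cc1C=[N+]=[N-])c1c2C=CC(C)(C)Oc2c(OCC=C)c(CC=C(C)C)c1O[Si](C)(C)C(C)(C)C
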